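**Retrosynthetic overview**
1. Target 22 ⇐ trione 21 (the C16 methyl is added last, from the alkene face) ⇐ β-diketone 20.
2. 20 ⇐ butenolide polyene 19 by one radical–polar crossover cascade that closes ring A, ring B, then ring C together with the bicyclo[3.2.2] bridge.
3. 19 ⇐ iodo lactone 10 + (Z)-diester 14 (enolate alkenylation, Claisen/Dieckmann seven-membered ring, sulfoxide elimination to the butenolide).
4. 10 ⇐ (R)-lactone 2 + acetate 9; 2 ⇐ hept-6-ynoic acid by an enantioselective γ-C–H lactonisation. This C6–O bond sets the stereocentre from which C5, C10, C9, C8, C14 and C11 are relayed.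
5. Ring order: γ-lactone → cycloheptenedione → (cascade) A → B → C/bridge.

Assumption: atoms are numbered andrastin-style (C1–C10 rings A/B, C23 the lactone carbonyl on C10, C11–C17 the bicyclic unit, C14 bearing CO2Me, C16 the carbinol carbon), and the ligand antipode of the manganese catalyst is the one that gives (R)-2.

**Step 1**
Reactants: 1 hept-6-ynoic acid
Product: 2 (5R)-5-(prop-2-yn-1-yl)oxolan-2-one
Conditions: the appropriate enantiomer of Mn(OTf)2(TIPS-pdp) (2 mol %, divalent manganese), H2O2 (aq., 2 equiv, syringe pump), CF3CH2OH, 0 °C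
Reagents that add atoms: none
Why: Proposed new method: the substrate carboxylate binds manganese, H2O2 is cleaved to a high-valent manganese-oxo carboxylate, this abstracts one of the two enantiotopic γ-hydrogens through a seven-membered transition state inside the chiral ligand pocket and the carbon radical rebounds onto the carboxylate oxygen with retention, which forms the C6–O bond and fixes C6; a β-lactone would be strained and the propargylic δ-CH2 and the alkyne lie outside the reach of the directed hydrogen transfer; closest known reaction type: manganese-catalysed, carboxylic-acid-directed enantioselective γ-C(sp3)–H lactonisation of branched and cyclic aliphatic acids with H2O2, not yet shown for an unbranched acid carrying an alkyne.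

**Step 2**
Reactants: 2 (5R)-5-(prop-2-yn-1-yl)oxolan-2-one
Product: 4 (5R)-5-[(2E)-3-iodo-2-methylprop-2-en-1-yl]oxolan-2-one, via alkenylalane 3 (not isolated)
Conditions: AlMe3 (2.5 equiv), Cp2ZrCl2 (20 mol %), H2O (1 equiv), CH2Cl2, −23 °C, 30 min; then I2, THF, −23 → 0 °C
Reagents that add atoms: trimethylaluminium, C[Al](C)C; iodine, II
Why: Negishi zirconium-catalysed syn-carboalumination puts CH3 on the internal and aluminium on the terminal alkyne carbon, and iodinolysis with retention gives the (E)-iodide; the water-accelerated variant is complete in minutes at −23 °C, which should spare the lactone.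

**Step 3**
Reactants: 4 (5R)-5-[(2E)-3-iodo-2-methylprop-2-en-1-yl]oxolan-2-one
Product: 5 (3RS,5S)-5-[(2E)-3-iodo-2-methylprop-2-en-1-yl]-3-(phenylsulfanyl)oxolan-2-one
Conditions: LiN(iPr)2, THF, −78 °C; PhSSPh, −78 → −20 °C
Reagents that add atoms: diphenyl disulfide, c1ccc(cc1)SSc1ccccc1
Why: Enolate sulfenylation at C10; the sulfide is a latent C5=C10 double bond, so the C6 stereocentre never meets base as a butenolide (the descriptor at C6 changes only because of CIP priorities).

**Step 4**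
Reactants: 6 5-bromo-2-methylpent-2-ene
Product: 7 (3S)-3-(2-bromoethyl)-2,2-dimethyloxirane
Conditions: ent-Shi ketone (30 mol %, the antipode of the D-fructose-derived ketone), KHSO5, K2CO3, MeCN/dimethoxymethane/aq. buffer (pH 10.5), 0 °C
Reagents that add atoms: potassium peroxymonosulfate, [K+].[O-]S(=O)(=O)OO
Why: Shi asymmetric epoxidation of a trisubstituted alkene; the ketone antipode is chosen so that the new C3–O stereocentre is S.

**Step 5**
Reactants: 7 (3S)-3-(2-bromoethyl)-2,2-dimethyloxirane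
Product: 8 (3S)-5-bromo-2-methylpent-1-en-3-ol
Conditions: Al(OiPr)3 (20 mol %), toluene, 110 °C
Reagents that add atoms: none
Why: Aluminium alkoxide-promoted epoxide to allylic alcohol isomerisation removes a methyl hydrogen and leaves the C3–O bond untouched, so C3 stays S.

**Step 6**
Reactants: 8 (3S)-5-bromo-2-methylpent-1-en-3-ol
Product: 9 (3S)-5-bromo-2-methylpent-1-en-3-yl acetate
Conditions: Ac2O, pyridine, DMAP (cat.), CH2Cl2, 0 °C → rt
Reagents that add atoms: acetic anhydride, CC(=O)OC(C)=O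
Why: DMAP-catalysed acetylation of the secondary alcohol installs the C3 acetate of the target with its final configuration.

**Step 7**
Reactants: 5 (3RS,5S)-5-[(2E)-3-iodo-2-methylprop-2-en-1-yl]-3-(phenylsulfanyl)oxolan-2-one; 9 (3S)-5-bromo-2-methylpent-1-en-3-yl acetate
Product: 10 (3S)-5-{(3RS,5S)-5-[(2E)-3-iodo-2-methylprop-2-en-1-yl]-2-oxo-3-(phenylsulfanyl)oxolan-3-yl}-2-methylpent-1-en-3-yl acetate
Conditions: LiN(SiMe3)2, THF/DMPU, −78 → 0 °C
Reagents that add atoms: none
Why: SN2 alkylation of the sulfur-stabilised lactone enolate by the primary bromide makes C10 quaternary; the new centre is a mixture, which does not matter because C10 becomes sp2 in step 12.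

**Step 8**
Reactants: 11 1,2-dimethoxy-4,5-dimethylbenzene
Product: 12 1,2-dimethoxy-4,5-dimethylcyclohexa-1,4-diene
Conditions: Li, NH3 (l), tBuOH, THF, −78 → −33 °C
Reagents that add atoms: none
Why: Birch reduction protonates the two unsubstituted ring carbons and leaves two tetrasubstituted alkenes.

**Step 9**
Reactants: 12 1,2-dimethoxy-4,5-dimethylcyclohexa-1,4-diene
Product: 14 dimethyl (3Z)-3,4-dimethylhex-3-enedioate, via primary ozonide 13 (not isolated)
Conditions: O3 (1.0 equiv), CH2Cl2, −78 °C; then Me2S, −78 °C → rt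
Reagents that add atoms: ozone, [O-][O+]=O
Why: Ozonolysis is selective for the far more electron-rich dimethoxy alkene and turns each enol ether carbon into a methyl ester, while the ring fixes the (Z) geometry of the remaining tetrasubstituted alkene (C12=C13 of the target).

**Step 10**
Reactants: 10 (3S)-5-{(3RS,5S)-5-[(2E)-3-iodo-2-methylprop-2-en-1-yl]-2-oxo-3-(phenylsulfanyl)oxolan-3-yl}-2-methylpent-1-en-3-yl acetate; 14 dimethyl (3Z)-3,4-dimethylhex-3-enedioate
Product: 15 dimethyl (2RS,3Z)-2-[(1E)-3-{(2S,4RS)-4-[(3S)-3-(acetyloxy)-4-methylpent-4-en-1-yl]-5-oxo-4-(phenylsulfanyl)oxolan-2-yl}-2-methylprop-1-en-1-yl]-3,4-dimethylhex-3-enedioate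
Conditions: 14 (2.2 equiv), LiN(SiMe3)2, toluene, −78 → 0 °C; then 10, Pd2(dba)3 (2.5 mol %), P(tBu)3 (10 mol %), rt
Reagents that add atoms: none
Why: Palladium-catalysed α-alkenylation of an ester enolate (Buchwald–Hartwig-type enolate coupling) joins C9 to C11 with retention of the (E) geometry; C11 forms as a mixture and is epimerisable.

**Step 11**
Reactants: 15 dimethyl (2RS,3Z)-2-[(1E)-3-{(2S,4RS)-4-[(3S)-3-(acetyloxy)-4-methylpent-4-en-1-yl]-5-oxo-4-(phenylsulfanyl)oxolan-2-yl}-2-methylprop-1-en-1-yl]-3,4-dimethylhex-3-enedioate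
Product: 17 methyl (1RS,4RS)-4-[(1E)-3-{(2S,4RS)-4-[(3S)-3-(acetyloxy)-4-methylpent-4-en-1-yl]-5-oxo-4-(phenylsulfanyl)oxolan-2-yl}-2-methylprop-1-en-1-yl]-2,3-dimethyl-5,7-dioxocyclohept-2-ene-1-carboxylate, via keto ester 16 (not isolated)
Conditions: LiN(iPr)2 (2.2 equiv), THF, −78 °C; AcCl (1.0 equiv); then KOtBu (2.0 equiv), tBuOH/THF, 0 °C → rt; aq. NH4Cl
Reagents that add atoms: acetyl chloride, CC(Cl)=O
Why: Crossed Claisen C-acetylation at the less hindered enolate carbon (C14), then an intramolecular Claisen (Dieckmann-type) attack of the acetyl carbon C16 on the C17 ester closes the seven-membered ring, driven by formation of the doubly stabilised diketo ester anion.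

**Step 12**
Reactants: 17 methyl (1RS,4RS)-4-[(1E)-3-{(2S,4RS)-4-[(3S)-3-(acetyloxy)-4-methylpent-4-en-1-yl]-5-oxo-4-(phenylsulfanyl)oxolan-2-yl}-2-methylprop-1-en-1-yl]-2,3-dimethyl-5,7-dioxocyclohept-2-ene-1-carboxylate
Product: 19 methyl (1RS,4RS)-4-[(1E)-3-{(2S)-4-[(3S)-3-(acetyloxy)-4-methylpent-4-en-1-yl]-5-oxo-2,5-dihydrofuran-2-yl}-2-methylprop-1-en-1-yl]-2,3-dimethyl-5,7-dioxocyclohept-2-ene-1-carboxylate, via sulfoxide 18 (not isolated)
Conditions: H2O2 (1.1 equiv), (CF3)2CHOH, 0 °C; then toluene, CaCO3, 100 °C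
Reagents that add atoms: none
Why: Chemoselective sulfide oxidation and thermal syn-elimination of the sulfoxide give the endocyclic butenolide under neutral conditions, so C6 is untouched.

**Step 13**
Reactants: 19 methyl (1RS,4RS)-4-[(1E)-3-{(2S)-4-[(3S)-3-(acetyloxy)-4-methylpent-4-en-1-yl]-5-oxo-2,5-dihydrofuran-2-yl}-2-methylprop-1-en-1-yl]-2,3-dimethyl-5,7-dioxocyclohept-2-ene-1-carboxylate
Product: 20 16-demethyl-16-deoxypenicimeroterpenoid A (CH2 at C16; 3S,5R,6S,8S,9R,10R,11R,14R)
Conditions: Co(C36H52N2O2), the cobalt complex of N,N'-bis(3,5-di-tert-butylsalicylidene)cyclohexane-1,2-diamine (5 mol %, divalent cobalt), N-fluoro-2,4,6-trimethylpyridinium triflate (1.2 equiv), PhSiH3 (1.1 equiv), (CF3)2CHOH/CH2Cl2, 0 °C → rt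
Reagents that add atoms: none
Why: Cobalt-hydride MHAT to the 1,1-disubstituted alkene starts a radical–polar crossover polycyclisation (known for polyenes with an electron-poor central alkene): the C4 radical adds to C5 anti to the C6 side chain (ring A, acetate axial in the chair), the C10 radical closes ring B 6-endo on the side-chain face with the C9 substituent equatorial, the C8 radical is oxidised to the cation and the enol carbon C14 attacks it opposite the lactone bridge (ring C and the bicyclo[3.2.2] bridge), while C11 and C14 funnel through their enols.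

**Step 14**
Reactants: 20 16-demethyl-16-deoxypenicimeroterpenoid A
Product: 21 16-demethyl-16-deoxy-16-oxopenicimeroterpenoid A (15,16,17-trione)
Conditions: Dess–Martin periodinane (2.5 equiv), pyridine, wet CH2Cl2, rt
Reagents that add atoms: water, O
Why: Dess–Martin oxidation of the active methylene of a 1,3-diketone to the vicinal tricarbonyl; C14 is quaternary and C11 a bridgehead, so C16 is the only enolisable position.

**Step 15**
Reactants: 21 16-demethyl-16-deoxy-16-oxopenicimeroterpenoid A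
Product: 22 penicimeroterpenoid A
Conditions: MeTi(OiPr)3 (1.5 equiv), Et2O/CH2Cl2, −78 → −30 °C; aq. NH4Cl
Reagents that add atoms: methyltitanium triisopropoxide, C[Ti](OC(C)C)(OC(C)C)OC(C)C
Why: Chemoselective 1,2-addition of the titanium methyl reagent to the central, most electrophilic carbonyl from the open C12=C13 face, away from the C7–C8–C9 bridge, puts CH3 over the alkene and OH over the saturated bridge, which is 16R.

**Compound list**
1 | hept-6-ynoic acid | C#CCCCCC(=O)O | starting material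
2 | (5R)-5-(prop-2-yn-1-yl)oxolan-2-one | O=C1CC[C@H](CC#C)O1 | intermediate
3 | dimethyl{(1E)-2-methyl-3-[(2R)-5-oxooxolan-2-yl]prop-1-en-1-yl}alane | O=C1CC[C@H](C/C(C)=C/[Al](C)C)O1 | intermediate
4 | (5R)-5-[(2E)-3-iodo-2-methylprop-2-en-1-yl]oxolan-2-one | O=C1CC[C@H](C/C(C)=C/I)O1 | intermediate
5 | (3RS,5S)-5-[(2E)-3-iodo-2-methylprop-2-en-1-yl]-3-(phenylsulfanyl)oxolan-2-one | O=C1C(Sc2ccccc2)C[C@H](C/C(C)=C/I)O1 | intermediate
6 | 5-bromo-2-methylpent-2-ene | CC(C)=CCCBr | starting material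
7 | (3S)-3-(2-bromoethyl)-2,2-dimethyloxirane | BrCC[C@@H]1OC1(C)C | intermediate
8 | (3S)-5-bromo-2-methylpent-1-en-3-ol | C=C(C)[C@@H](O)CCBr | intermediate
9 | (3S)-5-bromo-2-methylpent-1-en-3-yl acetate | C=C(C)[C@@H](OC(C)=O)CCBr | intermediate
10 | (3S)-5-{(3RS,5S)-5-[(2E)-3-iodo-2-methylprop-2-en-1-yl]-2-oxo-3-(phenylsulfanyl)oxolan-3-yl}-2-methylpent-1-en-3-yl acetate | C=C(C)[C@@H](OC(C)=O)CCC1(Sc2ccccc2)C[C@H](C/C(C)=C/I)OC1=O | intermediate
11 | 1,2-dimethoxy-4,5-dimethylbenzene | COc1cc(C)c(C)cc1OC | starting material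
12 | 1,2-dimethoxy-4,5-dimethylcyclohexa-1,4-diene | COC1=C(OC)CC(C)=C(C)C1 | intermediate
13 | 3a,7a-dimethoxy-5,6-dimethyl-3a,4,7,7a-tetrahydro-1,2,3-benzotrioxole (primary ozonide of 12) | COC12CC(C)=C(C)CC1(OC)OOO2 | intermediate
14 | dimethyl (3Z)-3,4-dimethylhex-3-enedioate | COC(=O)C/C(C)=C(C)\CC(=O)OC | intermediate
15 | dimethyl (2RS,3Z)-2-[(1E)-3-{(2S,4RS)-4-[(3S)-3-(acetyloxy)-4-methylpent-4-en-1-yl]-5-oxo-4-(phenylsulfanyl)oxolan-2-yl}-2-methylprop-1-en-1-yl]-3,4-dimethylhex-3-enedioate | C=C(C)[C@@H](OC(C)=O)CCC1(Sc2ccccc2)C[C@H](C/C(C)=C/C(C(=O)OC)/C(C)=C(C)\CC(=O)OC)OC1=O | intermediate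
16 | dimethyl (3Z)-2-acetyl-5-[(1E)-3-{(2S,4RS)-4-[(3S)-3-(acetyloxy)-4-methylpent-4-en-1-yl]-5-oxo-4-(phenylsulfanyl)oxolan-2-yl}-2-methylprop-1-en-1-yl]-3,4-dimethylhex-3-enedioate | C=C(C)[C@@H](OC(C)=O)CCC1(Sc2ccccc2)C[C@H](C/C(C)=C/C(C(=O)OC)/C(C)=C(C)\C(C(C)=O)C(=O)OC)OC1=O | intermediate
17 | methyl (1RS,4RS)-4-[(1E)-3-{(2S,4RS)-4-[(3S)-3-(acetyloxy)-4-methylpent-4-en-1-yl]-5-oxo-4-(phenylsulfanyl)oxolan-2-yl}-2-methylprop-1-en-1-yl]-2,3-dimethyl-5,7-dioxocyclohept-2-ene-1-carboxylate | C=C(C)[C@@H](OC(C)=O)CCC1(Sc2ccccc2)C[C@H](C/C(C)=C/C2C(C)=C(C)C(C(=O)OC)C(=O)CC2=O)OC1=O | intermediate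
18 | phenylsulfinyl analogue (sulfoxide) of 17 | C=C(C)[C@@H](OC(C)=O)CCC1(S(=O)c2ccccc2)C[C@H](C/C(C)=C/C2C(C)=C(C)C(C(=O)OC)C(=O)CC2=O)OC1=O | intermediate
19 | methyl (1RS,4RS)-4-[(1E)-3-{(2S)-4-[(3S)-3-(acetyloxy)-4-methylpent-4-en-1-yl]-5-oxo-2,5-dihydrofuran-2-yl}-2-methylprop-1-en-1-yl]-2,3-dimethyl-5,7-dioxocyclohept-2-ene-1-carboxylate | C=C(C)[C@@H](OC(C)=O)CCC1=C[C@H](C/C(C)=C/C2C(C)=C(C)C(C(=O)OC)C(=O)CC2=O)OC1=O | intermediate
20 | 16-demethyl-16-deoxypenicimeroterpenoid A (CH2 at C16) | COC(=O)[C@@]12C(=O)CC(=O)[C@@H](C(C)=C1C)[C@H]1[C@]34CC[C@H](OC(C)=O)C(C)(C)[C@H]3[C@H](C[C@@]12C)OC4=O | intermediate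
21 | 16-demethyl-16-deoxy-16-oxopenicimeroterpenoid A (15,16,17-trione) | COC(=O)[C@@]12C(=O)C(=O)C(=O)[C@@H](C(C)=C1C)[C@H]1[C@]34CC[C@H](OC(C)=O)C(C)(C)[C@H]3[C@H](C[C@@]12C)OC4=O | intermediate
22 | penicimeroterpenoid A (3S,5R,6S,8S,9R,10R,11R,14R,16R) | COC(=O)[C@@]12C(=O)[C@](C)(O)C(=O)[C@@H](C(C)=C1C)[C@H]1[C@]34CC[C@H](OC(C)=O)C(C)(C)[C@H]3[C@H](C[C@@]12C)OC4=O | target

**Step count and risks**
Total steps: 15. Longest linear sequence: 10 (steps 1, 2, 3, 7, 10, 11, 12, 13, 14, 15; the branch starting from 6 is equally long).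

Most likely to fail, step 13: four bonds form in one pot, C16 or an enol oxygen may capture the C8 cation, or the sequence may stop after ring B. The fallback sets out from 19 and comes back at 20. The radical part is run alone as a cobalt-catalysed MHAT cycloisomerisation (the chloro cobalt complex of the same salen ligand, trivalent cobalt, with catalytic PhSiH3 in benzene at rt). There the C8 radical ends by hydrogen loss and gives the rings A/B lactone with an exocyclic C8 methylene, bicyclic alkene F8. F8 is then ionised with Bi(OTf)3 in (CF3)2CHOH, so that the C8 cation closes onto C14 under thermodynamic control (O-alkylated enol ethers re-ionise), which gives 20.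

Second, step 11: C11–H is more acidic than the acetyl CH3, so the ring closure can be slow, the acylation can go to C11, and liberated methoxide can attack the C3 acetate. The fallback sets out from 15 and comes back at 17. The C14 enolate is acylated with tert-butyl malonyl chloride, ClC(=O)CH2CO2tBu, instead of acetyl chloride, which gives the 3-oxoglutarate, keto diester F6. Its C16 methylene is as acidic as C14–H, so 2 equiv of KOtBu at 0 °C form the C16 carbanion without touching C11–H. Ring closure then gives the cyclic tricarbonyl compound, tert-butyl ester F7, without free methoxide. Heating in wet toluene at 90 °C expels 2-methylpropene and CO2 and returns 17.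

Third, step 1 (the proposed new step): the enantioselectivity for an unbranched acid, oxidation at the propargylic δ-CH2 and oxidation of the alkyne are all untested. The fallback uses known chemistry; it replaces starting material 1 by commercial (S)-epichlorohydrin F1 and comes back at 2. F1 is opened at the epoxide CH2 with LiC≡CSiMe3 and BF3·OEt2 to the chlorohydrin, (2S)-1-chloro-5-(trimethylsilyl)pent-4-yn-2-ol F2. NaOH closes it to the epoxide, trimethyl{3-[(2S)-oxiran-2-yl]prop-1-yn-1-yl}silane F3. The dianion of acetic acid (LiCH2CO2Li) opens F3 at the terminal carbon to the hydroxy acid, (4R)-4-hydroxy-7-(trimethylsilyl)hept-6-ynoic acid F4. TsOH lactonises it to the silyl alkyne lactone, (5R)-5-[3-(trimethylsilyl)prop-2-yn-1-yl]oxolan-2-one F5, and Bu4NF/AcOH removes the silyl group to give 2.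

**Further compounds**
F1 | step 1 | (S)-2-(chloromethyl)oxirane | ClC[C@@H]1CO1
F2 | step 1 | (2S)-1-chloro-5-(trimethylsilyl)pent-4-yn-2-ol | ClC[C@@H](O)CC#C[Si](C)(C)C
F3 | step 1 | trimethyl{3-[(2S)-oxiran-2-yl]prop-1-yn-1-yl}silane | C[Si](C)(C)C#CC[C@H]1CO1
F4 | step 1 | (4R)-4-hydroxy-7-(trimethylsilyl)hept-6-ynoic acid | OC(=O)CC[C@@H](O)CC#C[Si](C)(C)C
F5 | step 1 | (5R)-5-[3-(trimethylsilyl)prop-2-yn-1-yl]oxolan-2-one | O=C1CC[C@H](CC#C[Si](C)(C)C)O1
F6 | step 11 | dimethyl (3Z)-2-[3-(tert-butoxy)-3-oxopropanoyl]-5-[(1E)-3-{(2S,4RS)-4-[(3S)-3-(acetyloxy)-4-methylpent-4-en-1-yl]-5-oxo-4-(phenylsulfanyl)oxolan-2-yl}-2-methylprop-1-en-1-yl]-3,4-dimethylhex-3-enedioate | C=C(C)[C@@H](OC(C)=O)CCC1(Sc2ccccc2)C[C@H](C/C(C)=C/C(C(=O)OC)/C(C)=C(C)\C(C(=O)CC(=O)OC(C)(C)C)C(=O)OC)OC1=O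
F7 | step 11 | 6-tert-butyl 1-methyl 4-[(1E)-3-{(2S,4RS)-4-[(3S)-3-(acetyloxy)-4-methylpent-4-en-1-yl]-5-oxo-4-(phenylsulfanyl)oxolan-2-yl}-2-methylprop-1-en-1-yl]-2,3-dimethyl-5,7-dioxocyclohept-2-ene-1,6-dicarboxylate | C=C(C)[C@@H](OC(C)=O)CCC1(Sc2ccccc2)C[C@H](C/C(C)=C/C2C(C)=C(C)C(C(=O)OC)C(=O)C(C(=O)OC(C)(C)C)C2=O)OC1=O
F8 | step 13 | rings A/B γ-lactone (3S,5R,6S,9R,10R) with exocyclic C8 methylene and the cycloheptenedione ester on C9 | COC(=O)C1C(=O)CC(=O)C(C(C)=C1C)[C@H]1[C@]23CC[C@H](OC(C)=O)C(C)(C)[C@H]2[C@H](CC1=C)OC3=O
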